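**Retrosynthetic overview**

1. A retro-[4+2] opening of the dihydropyran ring (ring O–spiro C bond and the adjoining CH2–CH2 bond) splits the C30 target into two C15 partners: (+)-alantolactone as the 2π partner and the 2-substituted acrolein of the divinylcyclohexane half as the 1-oxadiene.
2. Enabling feature: the 3,4-dihydro-2H-pyran ring, with its enol-ether unit O–CH=C and a spiro carbon that is at once the O-bearing C-2 of the pyran and the α-carbon of the γ-lactone C=O. This 2-acyl-dihydropyran is the retron of an enal/α-methylene-carbonyl hetero-Diels–Alder reaction.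
3. The divinylcyclohexane half is (1R,2R,4S), antipodal to commercial (−)-β-elemene (1S,2S,4R), so it is built from (S)-(+)-carvone: conjugate reduction/α-chlorination, vinyl Grignard addition with 1,2-vinyl shift (quaternary centre), then ketone → nitrile → acetyl → isopropenyl. The side-chain isopropenyl group is oxidised (ene chlorination) while it is the only 1,1-disubstituted alkene.
4. Ring order: the cyclohexane ring (from carvone) and the lactone and decalin rings (from alantolactone) are carried in intact; the dihydropyran ring is the only ring formed, and it is formed last.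

Key step: step 9

Remark on the chemistry: (+)-alantolactone (3aR,5S,8aR,9aR), whose configuration is exactly that of the lactone half of the target, and (S)-(+)-carvone are taken as the commercial chiral starting materials.

**Route**

Step 1
Reactants: 1 (S)-(+)-carvone
Product: 3 (2R,5S)-2-chloro-2-methyl-5-(prop-1-en-2-yl)cyclohexan-1-one, via lithium enolate 2 (not isolated)
Conditions: LiBH(s-Bu)3 (L-Selectride), THF, −78 °C; then N-chlorosuccinimide, −78 to 0 °C; H2O work-up
Reagents that add atoms: N-chlorosuccinimide, O=C1CCC(=O)N1Cl
Why: Conjugate (1,4) hydride reduction of the enone gives the tetrasubstituted lithium enolate regiospecifically, and its electrophilic α-chlorination should follow the stereoelectronically preferred axial attack on the half-chair with the isopropenyl group equatorial, so that chlorine ends axial and cis to the isopropenyl group (also the more stable epimer of a 2-halo-2-methylcyclohexanone), which sets C-2.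

Step 2
Reactants: 3 (2R,5S)-2-chloro-2-methyl-5-(prop-1-en-2-yl)cyclohexan-1-one
Product: 5 (2R,5S)-2-ethenyl-2-methyl-5-(prop-1-en-2-yl)cyclohexan-1-one, via magnesium chlorohydrinate 4 (not isolated)
Conditions: CH2=CHMgBr (1.1 equiv), THF, −78 to −20 °C; then toluene, 70 °C
Reagents that add atoms: vinylmagnesium bromide, C=C[Mg]Br
Why: Halohydrin semipinacol rearrangement (the classical α-halo ketone/Grignard route to α-substituted ketones): the vinyl nucleophile should add axially and anti to the axial C–Cl bond, and on warming the trans-diaxial vinyl group of the magnesium alkoxide migrates to the tertiary carbon with loss of chloride and inversion, which forms the quaternary centre with vinyl trans and methyl cis to the isopropenyl group, whereas an equatorial chloride lacks this alignment and should not lead to the epimeric ketone.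

Step 3
Reactants: 5 (2R,5S)-2-ethenyl-2-methyl-5-(prop-1-en-2-yl)cyclohexan-1-one
Product: 6 (2R,5S)-2-ethenyl-2-methyl-5-(prop-1-en-2-yl)cyclohexane-1-carbonitrile (both C-1 epimers)
Conditions: TosMIC, t-BuOK, EtOH (1.5 equiv), DME, 0 to 40 °C
Reagents that add atoms: p-toluenesulfonylmethyl isocyanide (TosMIC), Cc1ccc(cc1)S(=O)(=O)C[N+]#[C-]
Why: Van Leusen reductive cyanation (addition of the TosMIC anion, cyclisation to an oxazoline, ring opening, deformylation and loss of sulfinate) homologates the hindered ketone to the nitrile without touching the alkenes; the C-1 configuration is left open here because it is set later at the enolisable methyl ketone stage.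

Step 4
Reactants: 6 (2R,5S)-2-ethenyl-2-methyl-5-(prop-1-en-2-yl)cyclohexane-1-carbonitrile (both C-1 epimers)
Product: 7 (2R,5S)-5-(3-chloroprop-1-en-2-yl)-2-ethenyl-2-methylcyclohexane-1-carbonitrile (both C-1 epimers)
Conditions: Ca(OCl)2, CO2 (solid), CH2Cl2/H2O, 0 °C
Reagents that add atoms: calcium hypochlorite, [Ca+2].[O-]Cl.[O-]Cl
Why: Ene-type allylic chlorination by HOCl (generated from Ca(OCl)2 and CO2) should attack only the electron-rich 1,1-disubstituted isopropenyl group (the monosubstituted vinyl group and the nitrile are inert) and transposes the double bond to give the 2-(chloromethyl)allyl unit, which differentiates this side chain before the second isopropenyl group exists; no stereocentre is formed.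

Step 5
Reactants: 7 (2R,5S)-5-(3-chloroprop-1-en-2-yl)-2-ethenyl-2-methylcyclohexane-1-carbonitrile (both C-1 epimers)
Product: 8 (2R,5S)-5-[3-(acetyloxy)prop-1-en-2-yl]-2-ethenyl-2-methylcyclohexane-1-carbonitrile (both C-1 epimers)
Conditions: KOAc, n-Bu4NI (cat.), DMF, 50 °C
Reagents that add atoms: potassium acetate, CC(=O)[O-].[K+]
Why: SN2 displacement of the primary allylic chloride by acetate (iodide catalysis) installs the side-chain oxygen in a form that the next step removes without a separate deprotection.

Step 6
Reactants: 8 (2R,5S)-5-[3-(acetyloxy)prop-1-en-2-yl]-2-ethenyl-2-methylcyclohexane-1-carbonitrile (both C-1 epimers)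
Product: 10 1-[(1S,2R,5S)-2-ethenyl-5-(3-hydroxyprop-1-en-2-yl)-2-methylcyclohexyl]ethan-1-one, via dilithiated ketimine alkoxide 9 (not isolated)
Conditions: MeLi (4 equiv), Et2O, 0 °C to rt; 1 M aq HCl, THF, rt; then K2CO3, MeOH, rt
Reagents that add atoms: methyllithium, [Li]C; water, O
Why: Addition of MeLi to the nitrile stops at the N-lithio ketimine while the same reagent cleaves the acetate, acid hydrolysis gives the methyl ketone, and equilibration of the enolisable C-1 centre (acid, then K2CO3/MeOH) should place the acetyl group equatorial, trans to the vinyl group and cis to the side chain (thermodynamic control, reinforced by protonation of the enol anti to the adjacent axial methyl group).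

Step 7
Reactants: 10 1-[(1S,2R,5S)-2-ethenyl-5-(3-hydroxyprop-1-en-2-yl)-2-methylcyclohexyl]ethan-1-one
Product: 11 2-[(1S,3R,4R)-4-ethenyl-4-methyl-3-(prop-1-en-2-yl)cyclohexyl]prop-2-en-1-ol
Conditions: Ph3PCH3Br, t-BuOK (3.5 equiv each), THF, 0 to 60 °C
Reagents that add atoms: methyltriphenylphosphonium bromide, C[P+](c1ccccc1)(c1ccccc1)c1ccccc1.[Br-]
Why: Wittig methylenation with excess Ph3P=CH2 converts the hindered methyl ketone into the second isopropenyl group while the free hydroxyl is carried as its alkoxide; no new stereocentre is formed and the α-centre is already the stable epimer.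

Step 8
Reactants: 11 2-[(1S,3R,4R)-4-ethenyl-4-methyl-3-(prop-1-en-2-yl)cyclohexyl]prop-2-en-1-ol
Product: 12 2-[(1S,3R,4R)-4-ethenyl-4-methyl-3-(prop-1-en-2-yl)cyclohexyl]prop-2-enal
Conditions: MnO2 (activated), CH2Cl2, rt
Reagents that add atoms: none
Why: Allylic alcohol oxidation with MnO2 gives the 2-substituted acrolein chemoselectively under neutral conditions that leave the 1,5-diene and the stereocentres untouched.

Step 9
Reactants: 12 2-[(1S,3R,4R)-4-ethenyl-4-methyl-3-(prop-1-en-2-yl)cyclohexyl]prop-2-enal; 13 (+)-alantolactone
Product: 14 target CNP0175206.1 (spiro carbon R; ring oxygen syn to the two lactone ring-fusion hydrogens)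
Conditions: 13 (3 equiv), BHT (5 mol %), neat melt, 110 °C, sealed tube under Ar
Reagents that add atoms: none
Why: Thermal [4+2] cycloaddition in which the s-cis enal of 12 acts as the 1-oxa-1,3-diene (O=CH–C=CH2) and the exocyclic methylene of 13 as the 2π partner, an asynchronous concerted process in which the bond between the two unsubstituted CH2 termini leads and the carbonyl oxygen then closes onto the lactone α-carbon. The closest known reaction type is the head-to-head hetero-Diels–Alder dimerisation of α-methylene carbonyl compounds (acrolein and methacrolein dimers, spiro-dihydropyran dimers of 2-methylene ketones). The dihydropyran ring is closed by intermolecular cycloaddition, both ring bonds (CH2–CH2 and O–C spiro) being made suprafacially on each component, so no tether and no Baldwin mode is involved. The only new stereocentre, the spiro carbon, is fixed by approach of the oxadiene to the convex face of the cis-fused lactone, the face that carries the two ring-fusion hydrogens and is remote from the decalin, which places the ring oxygen syn to those hydrogens as required; endo/exo orientation is stereochemically silent because the diene termini carry no substituents. Regioselectivity (oxygen to the carbonyl-bearing alkene carbon) follows from the orbital coefficients and from stabilisation of the developing radical character α to both carbonyls, chemoselectivity for the cross-adduct over self-dimerisation of 12 is secured by the excess of 13 (whose ester carbonyl is a poor heterodiene, so 13 does not dimerise) and by the hindered α-substituent of 12, and the isolated vinyl, isopropenyl and trisubstituted alkenes are too electron-neutral to compete.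

**Compound list**

1 | (S)-(+)-carvone, (5S)-2-methyl-5-(prop-1-en-2-yl)cyclohex-2-en-1-one | CC1=CC[C@@H](CC1=O)C(C)=C | starting material
2 | lithium (5S)-2-methyl-5-(prop-1-en-2-yl)cyclohex-1-en-1-olate (not isolated) | [Li]OC1=C(C)CC[C@H](C(C)=C)C1 | intermediate
3 | (2R,5S)-2-chloro-2-methyl-5-(prop-1-en-2-yl)cyclohexan-1-one | Cl[C@]1(C)CC[C@H](C(=C)C)CC1=O | intermediate
4 | bromomagnesium (1R,2R,5S)-2-chloro-1-ethenyl-2-methyl-5-(prop-1-en-2-yl)cyclohexan-1-olate (not isolated) | Br[Mg]O[C@]1(C=C)[C@](C)(Cl)CC[C@H](C(C)=C)C1 | intermediate
5 | (2R,5S)-2-ethenyl-2-methyl-5-(prop-1-en-2-yl)cyclohexan-1-one | C=C[C@@]1(C)CC[C@H](C(=C)C)CC1=O | intermediate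
6 | (2R,5S)-2-ethenyl-2-methyl-5-(prop-1-en-2-yl)cyclohexane-1-carbonitrile, both C-1 epimers | C=C[C@@]1(C)CC[C@H](C(=C)C)CC1C#N | intermediate
7 | (2R,5S)-5-(3-chloroprop-1-en-2-yl)-2-ethenyl-2-methylcyclohexane-1-carbonitrile, both C-1 epimers | C=C[C@@]1(C)CC[C@H](C(=C)CCl)CC1C#N | intermediate
8 | (2R,5S)-5-[3-(acetyloxy)prop-1-en-2-yl]-2-ethenyl-2-methylcyclohexane-1-carbonitrile, both C-1 epimers | C=C[C@@]1(C)CC[C@H](C(=C)COC(C)=O)CC1C#N | intermediate
9 | N-lithio ketimine lithium alkoxide formed from 8 and MeLi (not isolated) | C=C[C@@]1(C)CC[C@H](C(=C)CO[Li])CC1C(C)=N[Li] | intermediate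
10 | 1-[(1S,2R,5S)-2-ethenyl-5-(3-hydroxyprop-1-en-2-yl)-2-methylcyclohexyl]ethan-1-one | C=C[C@@]1(C)CC[C@H](C(=C)CO)C[C@@H]1C(C)=O | intermediate
11 | 2-[(1S,3R,4R)-4-ethenyl-4-methyl-3-(prop-1-en-2-yl)cyclohexyl]prop-2-en-1-ol | C=C[C@@]1(C)CC[C@H](C(=C)CO)C[C@@H]1C(=C)C | intermediate
12 | 2-[(1S,3R,4R)-4-ethenyl-4-methyl-3-(prop-1-en-2-yl)cyclohexyl]prop-2-enal | C=C[C@@]1(C)CC[C@H](C(=C)C=O)C[C@@H]1C(=C)C | intermediate
13 | (+)-alantolactone, (3aR,5S,8aR,9aR)-5,8a-dimethyl-3-methylidene-3a,5,6,7,8,8a,9,9a-octahydronaphtho[2,3-b]furan-2(3H)-one | C=C1C(=O)O[C@@H]2C[C@@]3(C)CCC[C@H](C)C3=C[C@H]12 | starting material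
14 | CNP0175206.1, spiro-dihydropyran adduct of 12 and 13 (spiro carbon R) | C=C[C@@]1(C)CC[C@H](C2=CO[C@@]3(CC2)C(=O)O[C@@H]2C[C@@]4(C)CCC[C@H](C)C4=C[C@@H]23)C[C@@H]1C(=C)C | target

**Step count and risks**

Total step count: 9. Longest linear sequence: 9 steps (1 to 14); 13 enters in step 9.

Steps most likely to fail:

1. Step 9. The cycloaddition joins two electron-poor partners and may be slow, so that self-dimerisation or polymerisation of the acrolein competes; facial discrimination at the lactone methylene may also be incomplete. The fallback builds the same ring stepwise, carbon–oxygen bond first, from 13 and 12, and comes back at 14. Weitz–Scheffer epoxidation of the exocyclic methylene of 13 (t-BuOOH, DBU, CH2Cl2) on the convex face gives the spiro-epoxy lactone F1, which already carries the oxygen on the required face of the future spiro carbon. Opening at the primary carbon with MgI2 in Et2O gives the iodohydrin F2. A Giese addition of the derived primary radical to the acrolein 12 (Bu3SnH, AIBN, benzene, 80 °C, slow addition) forms the CH2–CH2 bond and gives a δ-hydroxy aldehyde that closes to the lactol F3. Dehydration of the lactol (MsCl, Et3N, CH2Cl2, 0 °C to rt) gives the enol ether 14.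

2. Step 2. Enolisation or halogen–metal exchange may outrun carbonyl addition, and the tertiary chloride may ionise or eliminate, or a ring bond may migrate, instead of the vinyl shift. The fallback sets out from 1 and comes back at 5, with the face of the quaternary centre controlled by a catalyst instead of by the rearrangement. The enolate 2 (L-Selectride, THF, −78 °C) is trapped with allyl chloroformate as the allyl enol carbonate F4. Palladium-catalysed decarboxylative asymmetric allylic alkylation (Pd2(dba)3, (R)-t-BuPHOX, THF, rt) gives the α-allyl ketone F5 with the allyl group trans to the isopropenyl group. Isomerisation of the allyl group (RuHCl(CO)(PPh3)3, toluene, 80 °C) gives the (E)-propenyl ketone F6, and ethenolysis (second-generation Grubbs catalyst, ethylene, CH2Cl2, 40 °C) gives 5.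

3. Step 3. The TosMIC anion may fail to add to the ketone, which is shielded by the adjacent quaternary centre, or enolisation may consume the base. The fallback sets out from 5 and comes back at 6 by a Wittig homologation instead of isocyanide chemistry. Methoxymethylenation (MeOCH2PPh3Cl, KN(SiMe3)2, THF, 0 °C to rt) gives the methyl enol ether F7, and mild hydrolysis (1 M aq HCl, THF, rt) gives the aldehyde F8. Condensation with NH2OH·HCl in pyridine gives the oxime F9, and dehydration (Burgess reagent, THF, 50 °C) gives the nitrile 6.

Further compounds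
F1 | step 9 | 11,13-epoxy-11,13-dihydroalantolactone, spiro-oxirane with the oxygen on the face of the ring-fusion hydrogens (C-11 = lactone α-carbon, C-13 = former methylene carbon) | C1O[C@]12C(=O)O[C@@H]3C[C@@]4(C)CCC[C@H](C)C4=C[C@H]23
F2 | step 9 | 11-hydroxy-13-iodo-11,13-dihydroalantolactone | O[C@@]1(CI)C(=O)O[C@@H]2C[C@@]3(C)CCC[C@H](C)C3=C[C@H]12
F3 | step 9 | lactol of the Giese adduct, 6-hydroxy-tetrahydropyran analogue of 14 (epimers at the two new sp3 carbons) | C=C[C@@]1(C)CC[C@H](C2C(O)O[C@@]3(CC2)C(=O)O[C@@H]2C[C@@]4(C)CCC[C@H](C)C4=C[C@@H]23)C[C@@H]1C(=C)C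
F4 | step 2 | prop-2-en-1-yl (5S)-2-methyl-5-(prop-1-en-2-yl)cyclohex-1-en-1-yl carbonate | C=CCOC(=O)OC1=C(C)CC[C@H](C(C)=C)C1
F5 | step 2 | (2R,5S)-2-methyl-5-(prop-1-en-2-yl)-2-(prop-2-en-1-yl)cyclohexan-1-one | C=CC[C@@]1(C)CC[C@H](C(=C)C)CC1=O
F6 | step 2 | (2R,5S)-2-methyl-2-[(1E)-prop-1-en-1-yl]-5-(prop-1-en-2-yl)cyclohexan-1-one | C/C=C/[C@@]1(C)CC[C@H](C(=C)C)CC1=O
F7 | step 3 | (1R,4S)-1-ethenyl-2-(methoxymethylidene)-1-methyl-4-(prop-1-en-2-yl)cyclohexane (E/Z mixture) | C=C[C@@]1(C)CC[C@H](C(=C)C)CC1=COC
F8 | step 3 | (2R,5S)-2-ethenyl-2-methyl-5-(prop-1-en-2-yl)cyclohexane-1-carbaldehyde (both C-1 epimers) | C=C[C@@]1(C)CC[C@H](C(=C)C)CC1C=O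
F9 | step 3 | oxime of F8 | C=C[C@@]1(C)CC[C@H](C(=C)C)CC1C=NO
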